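Percent of the substrate charged is the unit of these readings, so one reading divided by another is a pure number, and the useful one is c target over c substrate, the usual reaction quotient.

| flask | substrate | free enzyme | temperature | remark | time |
|---|---|---|---|---|---|
| autumn | 0.10 M | 0.0074 mol% | 25 °C | the very flask that is asked about, followed so far |  |
| noon | 0.067 M | 0.0074 mol% | 20 °C | run made earlier |  |
| flask | 0.10 M | 0.0074 mol% | 25 °C |  | 10 min |

autumn run (percent of the substrate charged)

| time / min | target / % | substrate / % |
|---|---|---|
| 1.33 | 79 | 18 |
| 2.50 | 82 | 17 |
| 4.00 | 82 | 18 |
| 5.00 | 83 | 14 |
| 6.00 | 80 | 13 |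

noon run (percent of the substrate charged)

| time / s | target / % | substrate / % |
|---|---|---|
| 25.0 | 57 | 45 |
| 50.0 | 73 | 30 |
| 80.0 | 73 | 23 |
| 90.0 | 75 | 25 |
| 120 | 75 | 24 |

(scatter of a reading: 1.5 percentage points)

- target, in percent of the substrate first charged, at 10 min
- what to do for the largest gain in target; "none" if nothing gains more than 2 percentage points (theta / eta / beta / gamma / none)
- target present, with what was taken out counted in, in percent of the substrate first charged, after beta
- target present, with what was taken out counted in, in percent of the substrate first charged, after gamma

- theta: at 10 min take out 90% of the target then present, then wait 5.0 min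
- eta: at 10 min raise the temperature by 25 K, then wait 5.0 min
- beta: at 10 min add free enzyme, 50.0% of the amount charged, then wait 5.0 min
- gamma: change nothing and wait 5.0 min more

- removed target is counted in
- additions bring no volume worth counting

In the autumn run, which is the flask asked about, pooling the readings up to 4.00 min gives 4.58. This reading is the stop ratio, c target over c substrate where the climb ends at this temperature. I take it as the ratio that a working enzyme in this flask restores at 25 °C, from either side.

The last two readings pool to 6.04, higher than the stop ratio; in common logarithms that is 0.661 rising to 0.781. Target stays flat while mean substrate falls 4.2 percentage points, more than the 1.5 points of one reading. So I read the enzyme in this flask as nearly idle by then.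

My reckoning follows. Target at 10 min stays near 81.8%, and gamma leaves it there. Beta brings fresh enzyme to a flask whose last readings stand above its stop ratio, so I expect target to fall back: the last readings' pooled sum of 95.0%, divided at the stop ratio, leaves 78.0%. Theta lowers the ratio and eta warms the flask, but I expect a nearly idle enzyme to do little with either, so I choose none. One number was not enough here: the ratio gives the direction, and its drift gives the sign of life.

The forecast gave 82%, 83% after beta, 82% after gamma and theta as best, saying “I lean to equilibrium, because the plateau is sharp and shifts with temperature”.

The flask gives 80.2% at 10 min, and the best choice is none.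

    substrate + free enzyme ⇌ complex (K = 26.2 /M, k = 15900 /M/s, Ea = 30.0 kJ/mol, ΔH = 25.0 kJ/mol)
    free enzyme + target → spent catalyst A (k = 0.0515 /M/s, Ea = 50.0 kJ/mol)
    complex ⇌ free enzyme + target (K = 0.190 M, k = 3590 /s, Ea = 47.0 kJ/mol, ΔH = 33.0 kJ/mol)
    complex → spent catalyst B (k = 0.0177 /s, Ea = 90.0 kJ/mol)
    substrate → uncatalysed product (k = 6.07 × 10⁻⁴ /s, Ea = 87.0 kJ/mol)
    free enzyme → unfolded enzyme (k = 5.45 × 10⁻⁴ /s, Ea = 235 kJ/mol)
    (constants at 25 °C)

Theta changes target by 1.2 points, gamma by −0.15 points to 80.0%, and beta by −3.4 points to 76.7%, with free enzyme at 0.429% of the catalyst charged at 10.0 min. Dividing this flask's target plus substrate at the stop ratio gives 77.0% for beta. Left to 100 min at the same temperature, this flask stands at a ratio of 154, far above the stop ratio of 4.58, with free enzyme at 0%.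

The earlier runs and the new flask come from a simulation with constants of no real substance; scatter was added.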